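How much substrate, mono adduct, bis adduct and triple product stand in this flask at the asked time?

- how much substrate there is at 12 d, in percent of the substrate charged
- how much mono adduct there is at 12 d, in percent of the substrate charged
- how much bis adduct there is at 12 d, in percent of the substrate charged
- how much triple product there is at 12 d, in percent of the substrate charged

- alder: substrate 20 mM; reagent 3.6 equiv; capture agent 1 mM; run made earlier
- flask: substrate 20 mM; reagent 1.80 equiv; capture agent 1.00 mM; time 12 d

alder run (percent of the substrate charged)

| time / d | substrate / % | mono adduct / % | bis adduct / % |
|---|---|---|---|
| 0.833 | 0 | 14.9 | 23.1 |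
| 1.67 | 0 | 5.0 | 10.1 |
| 2.50 | 0 | 2.2 | 6.0 |
| 4.00 | 0 | 0 | 1.7 |

(standard deviation of a reading: 1 percentage point)



In the alder run the readings of mono adduct fell from 14.9% to 0% and those of bis adduct from 23.1% to 1.7%, which reads as adducts going on to further additions. On each substrate 3 additions take 60.0 mM, and the alder run charged 72.0 mM of reagent, more than that. This flask charges 36.0 mM, less than that, so reagent is the limiting reagent here.

The reckoning for the bench is a balance, taken for when the reagent has been consumed and stands in these adducts. The addition room is the reagent charged less one addition taken as tied up per capture agent, 35.0 mM. Per substrate charged: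

mono adduct + 2 × bis adduct + 3 × triple product = 1.75

Leave the flask closed and add nothing; the balance is written for this charge.

The forecast expects substrate 3%, mono adduct 42%, bis adduct 30% and triple product 25%, holding that “the outcome is set by selectivity rather than time”. Its adducts put 1.77 into the balance.

The flask gives substrate 0.176%, mono adduct 33.6%, bis adduct 27.4% and triple product 26.4%, with reagent at 0%.

    substrate + bis adduct → side product (k = 0.0260 M⁻¹ min⁻¹)
    reagent + mono adduct → bis adduct + released group (k = 0.0480 M⁻¹ min⁻¹)
    reagent + bis adduct → triple product + released group (k = 0.0540 M⁻¹ min⁻¹)
    substrate + reagent → mono adduct + released group (k = 0.140 M⁻¹ min⁻¹)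
    mono adduct + capture agent → trapped intermediate (k = 0.900 M⁻¹ min⁻¹)

The forecast's mono adduct stands 8.4 percentage points above the flask's. In the flask the adducts hold 1.68 equiv of the room, and the remaining 0.0743 stands in side product, 7.43%, which holds one addition per unit counted. Bis adduct stands at 27.4% in this flask partly through the consumption of reagent together with the depletion of capture agent: the same flask gives 0% with reagent not consumed, and 2.49% with capture agent not depleted.

For the neighbour with 1.10 equiv of reagent the room is 1.05 per substrate. That neighbour's adducts hold 0.817, and its side product stands at 23.3%.

(Readings and results were generated by integration with constants of no real substance, noise included.)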